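**Retrosynthetic overview**
1. Target ⇒ tribromo bis-aldehyde; both CH2OH groups come from one NaBH4 reduction at the very end.
2. ⇒ triphenol lacking the two C5 bromines (both go in together, each ortho to a free 4-OH) ⇒ its bis-methyl ether (BBr3).
3. Key disconnection at the ring-B C2–O bond, but not as phenol + aryl halide: ring B is an o-quinone diazide and ring A is 2-bromoisovanillin. Rh-carbenoid O–H insertion with rearomatisation gives the 2-aryloxyphenol unit directly.
4. Quinone diazide ⇒ o-aminophenol ⇒ 2-nitroisovanillin.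
5. No ring is built: both benzene rings are bought as isovanillin derivatives. Ring B is only dearomatised (diazide) and rearomatised (key step).

Assumption: the target has no stereocentre and its diaryl ether axis rotates freely, so "single enantiomer" is read as the achiral compound drawn; 1 and 4 are taken as catalogue compounds.

**Step 1**
Reactants: 1 3-hydroxy-4-methoxy-2-nitrobenzaldehyde (2-nitroisovanillin)
Product: 2 2-amino-3-hydroxy-4-methoxybenzaldehyde
Conditions: Fe powder, AcOH/EtOH/H2O, 60 °C, N2; extractive work-up, used at once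
Reagents that add atoms: none
Why: Béchamp-type Fe/AcOH nitro reduction is chemoselective for ArNO2 over ArCHO and is the standard entry to 2-aminobenzaldehydes; no stereocentre is involved.

**Step 2**
Reactants: 2 2-amino-3-hydroxy-4-methoxybenzaldehyde
Product: 3 6-diazo-4-methoxy-5-oxocyclohexa-1,3-diene-1-carbaldehyde (o-quinone diazide, i.e. 2-diazonio-3-formyl-6-methoxyphenolate)
Conditions: t-BuONO (1.3 equiv), AcOH (cat.), THF, 0 °C, dark
Reagents that add atoms: tert-butyl nitrite, CC(C)(C)ON=O
Why: Aprotic diazotisation of an o-aminophenol gives the diazonium phenolate, which is the neutral o-quinone diazide (classical diazo-oxide formation), here stabilised by the flanking ring carbonyl and formyl groups.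

**Step 3 (key step)**
Reactants: 3 6-diazo-4-methoxy-5-oxocyclohexa-1,3-diene-1-carbaldehyde; 4 2-bromo-3-hydroxy-4-methoxybenzaldehyde (2-bromoisovanillin, 3 equiv, excess recovered)
Product: 5 2-bromo-3-(6-formyl-2-hydroxy-3-methoxyphenoxy)-4-methoxybenzaldehyde
Conditions: Rh2(esp)2 (1 mol %), 1,2-dichloroethane, 60 °C, slow addition of 3 over 2 h, dark
Reagents that add atoms: none
Why: Proposed new method: Rh(II) converts the acceptor-type diazo group of 3 into an electrophilic carbenoid at ring-B C2 (a masked 2-oxidophenyl cation), the phenolic O–H of 4 adds to give an oxonium ylide, and proton transfer to the ring oxygen rearomatises ring B to the 2-aryloxyphenol; aromatisation is the driving force, O–H capture is expected to outrun Wolff ring contraction and carbonyl-ylide formation with the aldehydes, and the site of the new C–O bond is fixed by where the nitro group sat; closest known reaction type: Rh(II)-catalysed O–H insertion of diazo carbonyl compounds and of diazonaphthoquinones/quinone diazides into alcohols and phenols.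

**Step 4**
Reactants: 5 2-bromo-3-(6-formyl-2-hydroxy-3-methoxyphenoxy)-4-methoxybenzaldehyde
Product: 6 2-bromo-3-(6-formyl-2,3-dihydroxyphenoxy)-4-hydroxybenzaldehyde
Conditions: BBr3 (6 equiv), CH2Cl2, −78 → 0 °C; then ice-water
Reagents that add atoms: none
Why: BBr3 Lewis-acid ether cleavage removes both O-methyl groups by bromide attack on the boron-complexed methyl ethers, while the diaryl ether, the aryl bromide and (after aqueous work-up) the aldehydes are untouched.

**Step 5**
Reactants: 6 2-bromo-3-(6-formyl-2,3-dihydroxyphenoxy)-4-hydroxybenzaldehyde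
Product: 7 2,5-dibromo-3-(4-bromo-6-formyl-2,3-dihydroxyphenoxy)-4-hydroxybenzaldehyde
Conditions: Br2 (2.1 equiv), AcOH, rt
Reagents that add atoms: bromine, BrBr
Why: Electrophilic aromatic bromination directed by the free 4-OH groups: on each ring C5 is ortho to 4-OH and meta to CHO (on ring B also para to the aryloxy oxygen), the vanillin → 5-bromovanillin selectivity, whereas C6 is ortho to CHO and disfavoured.

**Step 6**
Reactants: 7 2,5-dibromo-3-(4-bromo-6-formyl-2,3-dihydroxyphenoxy)-4-hydroxybenzaldehyde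
Product: 8 6-bromo-3-[2,5-dibromo-6-hydroxy-3-(hydroxymethyl)phenoxy]-4-(hydroxymethyl)benzene-1,2-diol (target CNP0104332.0)
Conditions: NaBH4 (6 equiv), THF/H2O (4:1), 0 °C → rt; cold aqueous work-up at pH 6–7
Reagents that add atoms: none
Why: Borohydride 1,2-reduction converts both aryl aldehydes into benzylic alcohols without touching aryl bromides or phenols, and the cold, methanol-free, near-neutral work-up avoids p-quinone-methide solvolysis of the 4-hydroxybenzyl alcohols; the product is achiral.

**Compound list**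
1 | 3-hydroxy-4-methoxy-2-nitrobenzaldehyde | O=Cc1ccc(OC)c(O)c1[N+](=O)[O-] | starting material
2 | 2-amino-3-hydroxy-4-methoxybenzaldehyde | Nc1c(C=O)ccc(OC)c1O | intermediate
3 | 6-diazo-4-methoxy-5-oxocyclohexa-1,3-diene-1-carbaldehyde | O=CC1=CC=C(OC)C(=O)C1=[N+]=[N-] | intermediate
4 | 2-bromo-3-hydroxy-4-methoxybenzaldehyde | O=Cc1ccc(OC)c(O)c1Br | starting material
5 | 2-bromo-3-(6-formyl-2-hydroxy-3-methoxyphenoxy)-4-methoxybenzaldehyde | O=Cc1ccc(OC)c(Oc2c(C=O)ccc(OC)c2O)c1Br | intermediate
6 | 2-bromo-3-(6-formyl-2,3-dihydroxyphenoxy)-4-hydroxybenzaldehyde | O=Cc1ccc(O)c(Oc2c(C=O)ccc(O)c2O)c1Br | intermediate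
7 | 2,5-dibromo-3-(4-bromo-6-formyl-2,3-dihydroxyphenoxy)-4-hydroxybenzaldehyde | O=Cc1cc(Br)c(O)c(Oc2c(C=O)cc(Br)c(O)c2O)c1Br | intermediate
8 | 6-bromo-3-[2,5-dibromo-6-hydroxy-3-(hydroxymethyl)phenoxy]-4-(hydroxymethyl)benzene-1,2-diol | OCc1cc(Br)c(O)c(Oc2c(CO)cc(Br)c(O)c2O)c1Br | target

**Total step count:** 6. **Longest linear sequence:** 6 steps (1 → 2 → 3 → 5 → 6 → 7 → 8; 4 is bought and enters at step 3).

**Three steps most likely to fail**

Step 3 is the main risk: the carbenoid may undergo Wolff ring contraction, form benzodioxoles with the aldehydes, or C-arylate. The fallback makes the ether by denitrative SNAr; it sets out from 1 and 4 and comes back to the route at 6. Compound 1 is O-benzylated (BnBr, K2CO3, DMF) to 3-(benzyloxy)-4-methoxy-2-nitrobenzaldehyde F1. Its nitro group is ortho to the formyl group and twisted out of plane by its two neighbours, so the phenoxide of 4 displaces it (Cs2CO3, DMSO, 90 °C) to give 3-[2-(benzyloxy)-6-formyl-3-methoxyphenoxy]-2-bromo-4-methoxybenzaldehyde F2. BBr3 (CH2Cl2, −78 → 0 °C) then removes the benzyl and both methyl groups and gives 6.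

Step 2 is the second risk: the free o-aminobenzaldehyde 2 may self-condense, or the formyl-substituted diazide 3 may be too labile to handle. The fallback carries the aldehyde of ring B as an acetal through the sensitive stages; it sets out from 1 and comes back at 5. Compound 1 is converted with ethylene glycol (TsOH, toluene, Dean–Stark) into 3-(1,3-dioxolan-2-yl)-6-methoxy-2-nitrophenol F3. Hydrogenation (H2, Pd/C, EtOAc) gives 2-amino-3-(1,3-dioxolan-2-yl)-6-methoxyphenol F4, and t-BuONO (THF, 0 °C, dark) gives 6-diazo-5-(1,3-dioxolan-2-yl)-2-methoxycyclohexa-2,4-dien-1-one F5. Rh2(esp)2-catalysed O–H insertion with 4 gives 2-bromo-3-[6-(1,3-dioxolan-2-yl)-2-hydroxy-3-methoxyphenoxy]-4-methoxybenzaldehyde F6, and 1 M HCl/THF releases the aldehyde to give 5.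

Step 5 is the third risk: ring B of 6 may brominate at C6 (para to its 3-OH), or the catechol may be oxidised. The fallback makes ring B vanillin-like, so that only the 4-OH directs; it sets out from 5 and comes back at 7. Compound 5 is methylated (MeI, K2CO3, DMF) to 2-bromo-3-(6-formyl-2,3-dimethoxyphenoxy)-4-methoxybenzaldehyde F7. Nucleophilic demethylation (LiCl, DMF, 150 °C) cleaves only the two methoxy groups para to a formyl group and gives 2-bromo-3-(6-formyl-3-hydroxy-2-methoxyphenoxy)-4-hydroxybenzaldehyde F8. Br2 (2.1 equiv, AcOH, rt) brominates ortho to each 4-OH to give 2,5-dibromo-3-(4-bromo-6-formyl-3-hydroxy-2-methoxyphenoxy)-4-hydroxybenzaldehyde F9, and BBr3 (CH2Cl2, −78 → 0 °C) cleaves the remaining methyl ether to give 7.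

**Further compounds**
F1 | step 3 | 3-(benzyloxy)-4-methoxy-2-nitrobenzaldehyde | O=Cc1ccc(OC)c(OCc2ccccc2)c1[N+](=O)[O-]
F2 | step 3 | 3-[2-(benzyloxy)-6-formyl-3-methoxyphenoxy]-2-bromo-4-methoxybenzaldehyde | O=Cc1ccc(OC)c(Oc2c(C=O)ccc(OC)c2OCc3ccccc3)c1Br
F3 | step 2 | 3-(1,3-dioxolan-2-yl)-6-methoxy-2-nitrophenol | COc1ccc(C2OCCO2)c([N+](=O)[O-])c1O
F4 | step 2 | 2-amino-3-(1,3-dioxolan-2-yl)-6-methoxyphenol | COc1ccc(C2OCCO2)c(N)c1O
F5 | step 2 | 6-diazo-5-(1,3-dioxolan-2-yl)-2-methoxycyclohexa-2,4-dien-1-one | COC1=CC=C(C2OCCO2)C(=[N+]=[N-])C1=O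
F6 | step 2 | 2-bromo-3-[6-(1,3-dioxolan-2-yl)-2-hydroxy-3-methoxyphenoxy]-4-methoxybenzaldehyde | O=Cc1ccc(OC)c(Oc2c(C3OCCO3)ccc(OC)c2O)c1Br
F7 | step 5 | 2-bromo-3-(6-formyl-2,3-dimethoxyphenoxy)-4-methoxybenzaldehyde | O=Cc1ccc(OC)c(Oc2c(C=O)ccc(OC)c2OC)c1Br
F8 | step 5 | 2-bromo-3-(6-formyl-3-hydroxy-2-methoxyphenoxy)-4-hydroxybenzaldehyde | O=Cc1ccc(O)c(Oc2c(C=O)ccc(O)c2OC)c1Br
F9 | step 5 | 2,5-dibromo-3-(4-bromo-6-formyl-3-hydroxy-2-methoxyphenoxy)-4-hydroxybenzaldehyde | O=Cc1cc(Br)c(O)c(Oc2c(C=O)cc(Br)c(O)c2OC)c1Br
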